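The ratio of target in the east run, 30.6% at 2.00 h over 21.4% at 3.00 h, taken as a logarithm to base ten, gives 0.155 h⁻¹. This is the loss slope, the decades of target lost per hour late in a run. As a reading from the north run, at other charges, it comes to 0.148 h⁻¹.

| flask | starting material | second substrate | free enzyme | remark | time |
|---|---|---|---|---|---|
| north-east | 20 mM | 12 mM | 1 µM | run made earlier |  |
| east | 20 mM | 12 mM | 4 µM | run made earlier |  |
| north | 40 mM | 12 mM | 2 µM | run made earlier |  |
| flask | 20 mM | 12.0 mM | 2.0 µM |  | 4.0 h |
- north-east (time / h: target / %, starting material / %): 0.333: 9.0, 87.9; 0.500: 13.8, 81.5; 1.00: 23.3, 61.2; 2.00: 32.1, 28.2; 3.00: 29.1, 12.3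
- east (time / h: target / %, starting material / %): 0.333: 34.3, 57.7; 0.500: 43.7, 41.5; 1.00: 44.4, 23.4; 2.00: 30.6, 14.4; 3.00: 21.4, 9.4
- north (time / h: target / %, starting material / %): 0.333: 8.9, 86.7; 0.500: 12.6, 79.4; 1.00: 20.4, 60.5; 2.00: 16.6, 45.6; 3.00: 11.8, 41.7

(standard deviation of a reading: 0.3 percentage points)
- on the list of suspects stand: starting material + free enzyme <-> first complex; first complex -> loaded enzyme + first product; second substrate + loaded enzyme <-> second complex; second complex -> free enzyme + target; target -> over-reaction product; target <-> isomer of the product; starting material + first product -> side product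
- the best time, 4.0 h at the latest, for target
- the amount of target, in percent of the starting material charged, at that time

The flask holds enzyme working through starting material. In the flask second substrate is charged at less than starting material, so target climbs towards a roof of 60.0%, the ratio of the two charges. Do not leave it past the peak: in the east run the hour from 2.00 h to 3.00 h divided target by 1.43.

The forecast puts the peak at 40.5% after 1.3 h and reads the late fall as “a non-enzymatic first-order loss”. My own reckoning starts from that peak and carries the slope to the end:

c(target) at 4.0 h = 40.5% × 0.699 ^ 2.70 = 15.4%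

The flask peaks at 41.6% after 1.26 h, with second substrate, the limiting reagent, down to 6.99% of its charge.

    starting material + free enzyme ⇌ first complex (K = 2000 M⁻¹, k = 1600 M⁻¹ s⁻¹)
    first complex → loaded enzyme + first product (k = 6.00 s⁻¹)
    second substrate + loaded enzyme ⇌ second complex (K = 240 M⁻¹, k = 5500 M⁻¹ s⁻¹)
    second complex → free enzyme + target (k = 3.70 s⁻¹)
    target → over-reaction product (k = 7.70 × 10⁻⁵ s⁻¹)
    target ⇌ isomer of the product (K = 0.870, k = 4.10 × 10⁻⁵ s⁻¹)
    starting material + first product → side product (k = 0.0170 M⁻¹ s⁻¹)

In the flask, from 2.00 h, with 0.170% of second substrate left, target falls from 34.3% to 17.2% at 4.00 h, a slope of 0.150 h⁻¹. The neighbour charged with 20 mM of second substrate reaches 55.7% and stands at 23.8% at 4.00 h, a fall that the loss slope spreads over 2.38 h.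

The readings were computed for an exercise.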